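**Analysis of the target**

The target 49 is a linear chain of seven benzene rings, A to G, joined only by six diaryl ether oxygens (A4–O–B1, B4–O–C1, C6–O–D1, D4–O–E1, E6–O–F1, F4–O–G1) and carrying eighteen free phenolic hydroxyls. It has no stereocentre and no carbon–carbon bond between rings. Rings A and G are the end groups (2,4,6-trihydroxyphenoxy and 3,4,5-trihydroxyphenyl), rings B, D and F are 1,4-dioxygenated 3,5-diols, and rings C and E are pentaoxygenated with a single hydrogen at position 2. The free polyphenol is oxidised easily by air, above all as its anions, so every hydroxyl has to stay masked until the last step. The main difficulty is the ether bonds: each of the six oxygens sits on one carbon flanked by two further oxygens (A4, B4, C6, D4, E6, F4), so these carbons can only be the phenol partner, and two of the partner carbons (C1 and E1) carry an ortho oxygen as well. In addition the five oxygens of rings C and E must be told apart, because only O1 and O6 become ether links. The route rests on ring C: C3, C4, C5 and C6 are four contiguous oxygen-bearing carbons, the pattern of a squaric acid diester, and C1–C2 with the B4 oxygen on C1 is an aryl vinyl ether unit; ring E repeats this pattern with the D4 oxygen.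

**Retrosynthetic reasoning**

49 from 48 (eighteen O–methyl bonds). All hydroxyls are carried as methyl ethers, the one group that survives organolithium reagents, hydrogenolysis, desilylation and heating to 110 °C. The forward step has to break only alkyl–oxygen bonds and leave the six aryl–oxygen–aryl links alone.

48 from 41 and 46 (bond G1–O). G1 has a hydrogen on each side and a methoxy group one carbon further on. That is the substitution an aryne addition produces: the F4 phenoxide of 41 attacks aryne 47, released from silyl triflate 46, at the carbon remote from the methoxy group. The hindered oxygen is the nucleophile and no coupling at a doubly flanked carbon is needed. 46 comes from 42 in three steps.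

41 from 39, 27 from 25, and 11 from 8, each with 7 (bonds F1–O, D1–O and B1–O). Rings B, D and F are the same unit: an ether carbon between two hydrogens, two methoxy groups, and a 4-oxygen that must be released afterwards. One building block therefore serves three times: 7, which releases aryne 9 and carries the 4-oxygen as a benzyl ether. The ring D aryne is used as this monomer and not as a preassembled block carrying rings E to G. An aryne is partly lost to side reactions and has to be taken in excess, so it should be the cheap partner; and the ortho bromination that leads to a silyl triflate is unambiguous on the symmetrical monomer 3 but would need selection among four electron-rich rings on a tetramer. The price is a longer linear sequence.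

39 from 34 and hence from 27 (ring E, bond E2–E3). The B4–O–C1 and D4–O–E1 bonds cannot be made by the aryne tactic, because an aryne of ring C or E would have an oxygen on both flanks and no regiocontrol. Ring E is therefore built onto the D4 oxygen of 27 by the same ring expansion as ring C.

25 from 24, 23 and 20 (ring C, bond C2–C3; the key disconnection). Cutting C2–C3 and reconnecting C3 to C6 leads back to the cyclobutenone 20, in which C3–C6 are the four squarate carbons and C1–C2 the 1-aryloxyvinyl group. On heating, 20 must open so that the vinyl group lies next to the ketene, then close and aromatise. What is gained is a pentaoxygenated ring in which O3 appears free and O6 silylated, so O3 can be methylated and O6 released for the next ether bond. The B4–O–C1 bond is never made by aryl coupling, because the B4 oxygen is already on the vinyl carbon. A tert-butyldimethylsilyl group is chosen because the aryl silyl ether in 23 has to survive K2CO3 during the methylation.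

20 from 19, and 19 from 17 and 18; 18 from 16, 15, 13, and finally 11 and 12. The carbinol carbon of 19 is formed by adding vinyllithium 18 to one carbonyl of dimethyl squarate 17. The anion must sit on the oxygen-bearing vinyl carbon and nowhere on the rings, which have several acidic positions between two oxygens. It is therefore generated by tin–lithium exchange from 16, not by deprotonation. 16 comes from hydrostannylation of the ethynyl ether 15, and 15 from phenol 11 and trichloroethene 12 via the dichlorovinyl ether 13.

7 from 1. The silyl triflate is made from a phenol by ortho bromination, O-silylation and a bromine–lithium exchange with silyl shift. The phenol 3 comes from aldehyde 1 by oxidative removal of the formyl carbon.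

**Alternatives that were turned down**

Alternative 1: Ring B from a pyranone.
- Disconnection: bonds B1–B2 and B1–B6. Carbons B2–B6 come from 3,5-dimethoxy-4H-pyran-4-one A2, and B1 with its ether oxygen from [(2,4,6-trimethoxyphenoxy)methyl]triphenylphosphonium chloride A3.
- Forward key step: the ylide of A3 adds to C2 of A2, which is activated at its carbonyl oxygen by iPr3SiOTf; ring opening and an intramolecular Wittig reaction then close ring B and give the silyl-protected dimer A1.
- For: the A4–O–B1 ether comes from O-alkylation of a phenol, the B4 oxygen emerges differentiated, and desilylation of A1 would give phenol 11 in fewer operations than the aryne route. On that point it is stronger.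
- Against: it spends the ring synthesis on the easiest part of the molecule. B1 lies between two hydrogens, which is the bond an aryne makes well. The hard bonds (B4–O–C1, D4–O–E1) and both pentaoxygenated rings are untouched. Mechanistically, the two methoxy donors lower the electrophilicity of C2 in A2, and an α-aryloxy ylide can lose aryloxide.
- Comparison: the aryne block 7 is needed for rings D and F anyway, so the saving is small, and the chosen strategy places ring construction where no coupling is available.

Alternative 2: Ring A folded from two acyclic esters.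
- Disconnection: bonds A2–A3 and A5–A6.
- Forward key step: NaOEt condenses both methylene carbons of diethyl 3-oxopentanedioate A6 with the two ester groups of the aryloxymalonate A5, which carries the permethylated rings B–G. The product is the diester A4.
- For: the chemistry is cheap, the three ring A hydroxyls appear free, and the A4–O bond is made on the way to A5 by O-alkylation at a B1 oxygen that has a hydrogen on each side.
- Against: ring A is the ring that can be bought ready-made as 8. The condensation comes at the very end on a hexamer, a double Claisen closure that is low-yielding even on simple substrates. Two ester groups must then be hydrolysed and decarboxylated. All the difficult bonds lie inside A5 and are left to other methods.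
- Comparison: in step economy it adds three or more late steps to replace a single aryne addition, and it gives nothing toward rings C and E.

Alternative 3: Central ring D by Danheiser benzannulation.
- Disconnection: bonds D5–D6 and D1–D2, with D4–D5 broken and re-formed; ring D arises from two halves.
- Forward key step: the ethynyl ether A8 of the rings A–C phenol is heated with the racemic 4-aryloxy-3-ethoxycyclobutenone A9 carrying rings E–G. A9 opens thermally, its ketene function adds across the triple bond of A8, and a second ring opening followed by six-electron closure gives the heptamer A7, with D5 hydroxyl free and D3 as ethyl ether.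
- For: this is a 3 + 3 union, and both ether bonds of ring D are present before the ring exists. On convergence it is clearly stronger than the chosen route, whose longest sequence is 28 steps.
- Against: both halves still contain a pentaoxygenated ring (C in A8, E in A9) for which this plan offers nothing. A9 needs the hindered E1 oxygen of a rings E–G unit attached to the sp3 carbon of a four-membered ring. The key step joins two crowded, thermally sensitive partners at the last stage, where an intermolecular ketene–alkyne cycloaddition must beat ketene dimerisation.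
- Comparison: the chosen strategy gives up convergence but makes each pentaoxygenated ring intramolecularly, and its oxygens come out differentiated.

Key step: step 12

Assumption (remark on the chemistry): 1, 8, 12, 17 and 42 are taken as purchasable. Rings and ring atoms are lettered and numbered as in the analysis, and "permethylated" means that every ring oxygen not named otherwise is a methyl ether. Aryne 9 is a transient that CsF releases afresh from 7 each time 7 is used (steps 5, 15 and 25); it carries one number and stands on the Product line of step 5, where it first forms.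

**Route**

Step 1
Reactants: 1 4-(benzyloxy)-3,5-dimethoxybenzaldehyde
Product: 3 4-(benzyloxy)-3,5-dimethoxyphenol, via aryl formate 2 (not isolated)
Conditions: mCPBA, CH2Cl2, 0 °C to rt; aq NaHCO3 wash; then K2CO3 (cat.), MeOH, rt
Reagents that add atoms: 3-chloroperoxybenzoic acid, O=C(OO)c1cccc(Cl)c1
Why: Baeyer–Villiger oxidation; in this electron-rich benzaldehyde the aryl group migrates in preference to hydride to give formate 2, and K2CO3-catalysed methanolysis frees the phenol (Dakin-type overall), the benzyl ether being inert.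

Step 2
Reactants: 3 4-(benzyloxy)-3,5-dimethoxyphenol
Product: 4 4-(benzyloxy)-2-bromo-3,5-dimethoxyphenol
Conditions: NBS (1.0 equiv), CH2Cl2, −78 °C to 0 °C
Reagents that add atoms: N-bromosuccinimide, O=C1CCC(=O)N1Br
Why: Electrophilic aromatic bromination ortho to the free hydroxyl; the two ortho positions of 3 are equivalent and the para position is blocked, so one equivalent at low temperature should stop at the monobromide.

Step 3
Reactants: 4 4-(benzyloxy)-2-bromo-3,5-dimethoxyphenol
Product: 5 [4-(benzyloxy)-2-bromo-3,5-dimethoxyphenoxy]trimethylsilane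
Conditions: HMDS, THF, 65 °C; evaporate
Reagents that add atoms: hexamethyldisilazane, C[Si](C)(C)N[Si](C)(C)C
Why: O-silylation of a phenol with a disilazane, ammonia being the only by-product; the crude silyl ether is taken on after evaporation.

Step 4
Reactants: 5 [4-(benzyloxy)-2-bromo-3,5-dimethoxyphenoxy]trimethylsilane
Product: 7 4-(benzyloxy)-3,5-dimethoxy-2-(trimethylsilyl)phenyl trifluoromethanesulfonate, via lithium phenolate 6 (not isolated)
Conditions: n-BuLi, THF, −78 °C; then Tf2O, −78 °C to rt
Reagents that add atoms: trifluoromethanesulfonic anhydride, O=S(=O)(OS(=O)(=O)C(F)(F)F)C(F)(F)F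
Why: Bromine–lithium exchange followed by anionic 1,3 oxygen-to-carbon silyl migration (retro-Brook rearrangement) gives the ortho-silyl phenolate 6, which is triflated on oxygen; this is the standard entry to 2-(trimethylsilyl)aryl triflates as aryne precursors.

Step 5
Reactants: 7 4-(benzyloxy)-3,5-dimethoxy-2-(trimethylsilyl)phenyl trifluoromethanesulfonate; 8 2,4,6-trimethoxyphenol
Product: 10 2-[4-(benzyloxy)-3,5-dimethoxyphenoxy]-1,3,5-trimethoxybenzene (rings A–B dimer with B4 benzyl ether), via aryne 9 (not isolated)
Conditions: 7 (1.3 equiv), CsF (3 equiv), MeCN, rt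
Reagents that add atoms: none
Why: Aryne O-arylation of a phenol: CsF induces 1,2-elimination of 7 to aryne 9, and the phenoxide of 8 adds at the aryne carbon remote from the neighbouring methoxy group (the developing aryl anion is stabilised ortho to that oxygen), so the ether oxygen arrives at B1 between two hydrogens and the anion is protonated by the phenol.

Step 6
Reactants: 10 rings A–B dimer with B4 benzyl ether
Product: 11 2,6-dimethoxy-4-(2,4,6-trimethoxyphenoxy)phenol (rings A–B phenol with B4 hydroxyl free)
Conditions: H2 (1 atm), Pd/C, EtOAc/MeOH, rt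
Reagents that add atoms: none
Why: Catalytic hydrogenolysis of a benzyl ether; methyl and diaryl ethers are inert.

Step 7
Reactants: 11 rings A–B phenol; 12 trichloroethene
Product: 13 2-{4-[(E)-1,2-dichloroethenyloxy]-3,5-dimethoxyphenoxy}-1,3,5-trimethoxybenzene
Conditions: K2CO3, DMF, 70 °C
Reagents that add atoms: none
Why: Elimination–addition: K2CO3 converts 12 into dichloroethyne in the flask and the phenoxide adds across it in anti fashion, the usual route from phenols to (E)-1,2-dichlorovinyl ethers; the small linear electrophile is not hindered by the two ortho methoxy groups.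

Step 8
Reactants: 13 (E)-1,2-dichloroethenyl ether of 11
Product: 15 2-[4-(ethynyloxy)-3,5-dimethoxyphenoxy]-1,3,5-trimethoxybenzene, via lithium acetylide 14 (not isolated)
Conditions: n-BuLi (2.2 equiv), THF, −78 °C to −40 °C; then MeOH, −78 °C
Reagents that add atoms: none
Why: Conversion of a dichlorovinyl ether into an alkynyl ether: vinyl deprotonation, β-elimination of LiCl and chlorine–lithium exchange give acetylide 14, which is protonated cold; at −78 °C these events are much faster than ring lithiation, and the hydration-prone ynol ether is used at once.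

Step 9
Reactants: 15 ethynyl ether of 11
Product: 16 tributyl{1-[2,6-dimethoxy-4-(2,4,6-trimethoxyphenoxy)phenoxy]ethenyl}stannane
Conditions: Bu3SnH, Pd(PPh3)4 (cat.), THF, 0 °C
Reagents that add atoms: tributyltin hydride, CCCC[SnH](CCCC)CCCC
Why: Palladium-catalysed syn hydrostannylation of a 1-alkoxyalkyne, which places tin on the oxygen-bearing carbon and hydrogen on the terminal carbon to give the 1-stannylvinyl ether; purification on a base-washed support avoids protodestannylation.

Step 10
Reactants: 16 1-stannylvinyl ether; 17 dimethyl squarate (3,4-dimethoxycyclobut-3-ene-1,2-dione)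
Product: 19 racemic 4-hydroxy-2,3-dimethoxy-4-{1-[2,6-dimethoxy-4-(2,4,6-trimethoxyphenoxy)phenoxy]ethenyl}cyclobut-2-en-1-one, via vinyllithium 18 (not isolated)
Conditions: n-BuLi, THF, −78 °C; then 17, THF, −78 °C; aq NH4Cl
Reagents that add atoms: none
Why: Tin–lithium exchange gives vinyllithium 18 specifically at the carbon α to oxygen, and 18 adds 1,2 to one of the two equivalent carbonyls of 17 (standard organolithium addition to a squaric ester); the quaternary stereocentre forms as a racemate, which does not matter because it becomes sp2 in step 12.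

Step 11
Reactants: 19 racemic 4-hydroxycyclobutenone
Product: 20 racemic 4-[(tert-butyldimethylsilyl)oxy]-2,3-dimethoxy-4-{1-[2,6-dimethoxy-4-(2,4,6-trimethoxyphenoxy)phenoxy]ethenyl}cyclobut-2-en-1-one
Conditions: TBSOTf, 2,6-lutidine, CH2Cl2, −78 °C to 0 °C
Reagents that add atoms: tert-butyldimethylsilyl trifluoromethanesulfonate, CC(C)(C)[Si](C)(C)OS(=O)(=O)C(F)(F)F
Why: Silylation of a tertiary carbinol with a silyl triflate and a hindered pyridine base; the buffered cold conditions spare the acid-labile enol ether.

Step 12
Reactants: 20 racemic 4-silyloxy-4-(1-aryloxyethenyl)cyclobutenone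
Product: 23 4-[(tert-butyldimethylsilyl)oxy]-2,3-dimethoxy-5-[2,6-dimethoxy-4-(2,4,6-trimethoxyphenoxy)phenoxy]phenol (rings A–C trimer with C3 hydroxyl free and C6 silyl ether), via dienylketene 21 (not isolated), via cyclohexadienone 22 (not isolated)
Conditions: toluene (0.01 M, degassed), 110 °C, argon
Reagents that add atoms: none
Why: Thermal Moore rearrangement; the closest known reaction type is the ring expansion of squarate-derived 4-alkenyl- and 4-aryl-4-oxycyclobutenones to hydroquinone derivatives. At 110 °C the bond between the carbonyl carbon and the quaternary carbon of 20 breaks in a conrotatory four-electron electrocyclic opening to give dienylketene 21. Ring C is then closed by a thermal disrotatory six-electron electrocyclisation in which the ketene carbon (future C3) bonds to the CH2 terminus of the aryloxyvinyl group (future C2), giving the 6H-cyclohexa-2,4-dienone 22, and enolisation with loss of a C2 hydrogen aromatises it to phenol 23. No stereocentre is formed, and the racemic quaternary centre of 20 becomes the sp2 carbon C6. The selectivity needed is torquoselectivity in the ring opening: the silyloxy donor on the breaking bond rotates outward, helped by the bulk of the tert-butyldimethylsilyl group, so the vinyl group turns inward and lies cis to the ketene, the only geometry from which closure is possible. The same event leaves the four squarate oxygens differentiated, O3 free, O4 and O5 methylated and O6 silylated. High dilution in a degassed aprotic solvent keeps the ketene from being acylated by the product phenol and protects the electron-rich product from oxidation.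

Step 13
Reactants: 23 rings A–C trimer with C3 hydroxyl free and C6 silyl ether
Product: 24 tert-butyldimethyl{2,3,4-trimethoxy-6-[2,6-dimethoxy-4-(2,4,6-trimethoxyphenoxy)phenoxy]phenoxy}silane
Conditions: MeI, K2CO3, acetone, 40 °C, argon
Reagents that add atoms: iodomethane, CI
Why: Williamson O-methylation of the only free phenol, which has an ortho hydrogen and reacts readily; the doubly flanked aryl tert-butyldimethylsilyl ether at C6 is stable to K2CO3 in acetone, and methylation removes the oxidation-prone free hydroquinone monoether.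

Step 14
Reactants: 24 C6 silyl ether of the permethylated rings A–C trimer
Product: 25 2,3,4-trimethoxy-6-[2,6-dimethoxy-4-(2,4,6-trimethoxyphenoxy)phenoxy]phenol (rings A–C phenol with C6 hydroxyl free)
Conditions: Bu4NF, AcOH, THF, 0 °C
Reagents that add atoms: none
Why: Fluoride cleavage of an aryl silyl ether, driven by Si–F bond formation and buffered with acetic acid so that the electron-rich phenol is not left as its anion.

Step 15
Reactants: 25 rings A–C phenol; 7 aryne precursor
Product: 26 permethylated rings A–D tetramer with D4 benzyl ether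
Conditions: 7 (1.5 equiv), CsF (3 equiv), MeCN, rt
Reagents that add atoms: none
Why: Aryne O-arylation as in step 5: CsF again releases aryne 9 from 7, and the crowded C6 phenoxide attacks it at the carbon remote from the methoxy group, forming the C6–O–D1 ether with hydrogens at D2 and D6; a metal-free addition to an unhindered, very reactive electrophile suits a phenol flanked by aryloxy and methoxy groups.

Step 16
Reactants: 26 rings A–D tetramer with D4 benzyl ether
Product: 27 permethylated rings A–D tetramer with D4 hydroxyl free
Conditions: H2 (1 atm), Pd/C, EtOAc/MeOH, rt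
Reagents that add atoms: none
Why: Catalytic hydrogenolysis of the benzyl ether, as in step 6.

Step 17
Reactants: 27 rings A–D phenol; 12 trichloroethene
Product: 28 (E)-1,2-dichloroethenyl ether of 27 at the D4 oxygen
Conditions: K2CO3, DMF, 70 °C
Reagents that add atoms: none
Why: Elimination–addition via dichloroethyne made in the flask, as in step 7; 27 has the same 4-aryloxy-2,6-dimethoxyphenol environment as 11.

Step 18
Reactants: 28 dichloroethenyl ether of 27
Product: 30 ethynyl ether of 27 at the D4 oxygen, via lithium acetylide 29 (not isolated)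
Conditions: n-BuLi (2.2 equiv), THF, −78 °C to −40 °C; then MeOH, −78 °C
Reagents that add atoms: none
Why: Dichlorovinyl ether to alkynyl ether conversion (deprotonation, loss of LiCl, chlorine–lithium exchange, protonation), as in step 8; the low temperature keeps n-BuLi from metalating ring positions that lie between two oxygens.

Step 19
Reactants: 30 ethynyl ether of 27
Product: 31 1-(tributylstannyl)ethenyl ether of 27 at the D4 oxygen
Conditions: Bu3SnH, Pd(PPh3)4 (cat.), THF, 0 °C
Reagents that add atoms: tributyltin hydride, CCCC[SnH](CCCC)CCCC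
Why: Palladium-catalysed syn hydrostannylation of the alkoxyalkyne, with tin delivered to the oxygen-bearing carbon, as in step 9.

Step 20
Reactants: 31 1-stannylvinyl ether of 27; 17 dimethyl squarate
Product: 33 racemic 4-hydroxy-2,3-dimethoxy-4-(1-aryloxyethenyl)cyclobut-2-en-1-one (aryl = permethylated rings A–D unit bonded at D4), via vinyllithium 32 (not isolated)
Conditions: n-BuLi, THF, −78 °C; then 17, THF, −78 °C; aq NH4Cl
Reagents that add atoms: none
Why: Tin–lithium exchange and 1,2-addition of the vinyllithium to the squaric ester, as in step 10; the racemic quaternary centre is lost in step 22.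

Step 21
Reactants: 33 racemic 4-hydroxycyclobutenone
Product: 34 racemic 4-[(tert-butyldimethylsilyl)oxy]-2,3-dimethoxy-4-(1-aryloxyethenyl)cyclobut-2-en-1-one (aryl = permethylated rings A–D unit bonded at D4)
Conditions: TBSOTf, 2,6-lutidine, CH2Cl2, −78 °C to 0 °C
Reagents that add atoms: tert-butyldimethylsilyl trifluoromethanesulfonate, CC(C)(C)[Si](C)(C)OS(=O)(=O)C(F)(F)F
Why: Silylation of the tertiary carbinol with silyl triflate and hindered base, as in step 11.

Step 22
Reactants: 34 racemic 4-silyloxycyclobutenone
Product: 37 permethylated rings A–E pentamer with E3 hydroxyl free and E6 tert-butyldimethylsilyl ether, via dienylketene 35 (not isolated), via cyclohexadienone 36 (not isolated)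
Conditions: toluene (0.01 M, degassed), 110 °C, argon
Reagents that add atoms: none
Why: The same thermal Moore rearrangement as in step 12: conrotatory opening of 34 with outward rotation of the silyloxy group gives dienylketene 35, six-electron electrocyclisation forms the E2–E3 bond and ring E (36), and enolisation gives the phenol; no stereocentre is formed.

Step 23
Reactants: 37 pentamer with E3 hydroxyl free
Product: 38 permethylated rings A–E pentamer with E6 tert-butyldimethylsilyl ether
Conditions: MeI, K2CO3, acetone, 40 °C, argon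
Reagents that add atoms: iodomethane, CI
Why: Williamson O-methylation of the single free phenol, as in step 13; the hindered aryl silyl ether is retained.

Step 24
Reactants: 38 pentamer E6 silyl ether
Product: 39 permethylated rings A–E pentamer with E6 hydroxyl free
Conditions: Bu4NF, AcOH, THF, 0 °C
Reagents that add atoms: none
Why: Buffered fluoride cleavage of the aryl silyl ether, as in step 14.

Step 25
Reactants: 39 rings A–E phenol; 7 aryne precursor
Product: 40 permethylated rings A–F hexamer with F4 benzyl ether
Conditions: 7 (1.5 equiv), CsF (3 equiv), MeCN, rt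
Reagents that add atoms: none
Why: Aryne O-arylation as in steps 5 and 15: CsF releases aryne 9 from 7 once more, and the E6 phenoxide adds to it at the carbon remote from methoxy, forming the E6–O–F1 ether.

Step 26
Reactants: 40 hexamer with F4 benzyl ether
Product: 41 permethylated rings A–F hexamer with F4 hydroxyl free
Conditions: H2 (1 atm), Pd/C, EtOAc/MeOH, rt
Reagents that add atoms: none
Why: Catalytic hydrogenolysis of the benzyl ether, as in step 6.

Step 27
Reactants: 42 3,4,5-trimethoxyphenol
Product: 43 2-bromo-3,4,5-trimethoxyphenol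
Conditions: NBS (1.0 equiv), CH2Cl2, −78 °C to 0 °C
Reagents that add atoms: N-bromosuccinimide, O=C1CCC(=O)N1Br
Why: Electrophilic bromination ortho to the hydroxyl; the two ortho positions are equivalent and para is blocked, as in step 2.

Step 28
Reactants: 43 2-bromo-3,4,5-trimethoxyphenol
Product: 44 (2-bromo-3,4,5-trimethoxyphenoxy)trimethylsilane
Conditions: HMDS, THF, 65 °C; evaporate
Reagents that add atoms: hexamethyldisilazane, C[Si](C)(C)N[Si](C)(C)C
Why: O-silylation of the phenol with a disilazane, as in step 3.

Step 29
Reactants: 44 (2-bromo-3,4,5-trimethoxyphenoxy)trimethylsilane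
Product: 46 3,4,5-trimethoxy-2-(trimethylsilyl)phenyl trifluoromethanesulfonate, via lithium phenolate 45 (not isolated)
Conditions: n-BuLi, THF, −78 °C; then Tf2O, −78 °C to rt
Reagents that add atoms: trifluoromethanesulfonic anhydride, O=S(=O)(OS(=O)(=O)C(F)(F)F)C(F)(F)F
Why: Bromine–lithium exchange, retro-Brook silyl migration and O-triflation, as in step 4.

Step 30
Reactants: 41 rings A–F phenol; 46 ring G aryne precursor
Product: 48 permethylated heptamer (octadecamethyl ether of 49), via aryne 47 (not isolated)
Conditions: 46 (1.5 equiv), CsF (3 equiv), MeCN, rt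
Reagents that add atoms: none
Why: Aryne O-arylation: aryne 47 carries its methoxy groups at positions 3 to 5, so the F4 phenoxide adds at the remote carbon and ring G arrives as the 3,4,5-trimethoxyphenyl ether.

Step 31
Reactants: 48 permethylated heptamer
Product: 49 target heptamer with eighteen free hydroxyls
Conditions: BBr3 (excess), CH2Cl2, −78 °C to rt, argon; then MeOH, H2O, 0 °C
Reagents that add atoms: none
Why: Lewis-acid cleavage of aryl methyl ethers: BBr3 binds each methoxy oxygen and bromide attacks the methyl carbon (SN2), so only alkyl–oxygen bonds break and the six diaryl ether links remain; hydrolysis of the aryl borates gives the polyphenol, which has no stereocentre.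

**Compound list**

1 | 4-(benzyloxy)-3,5-dimethoxybenzaldehyde | COc1cc(C=O)cc(OC)c1OCc1ccccc1 | starting material
2 | 4-(benzyloxy)-3,5-dimethoxyphenyl formate | COc1cc(OC=O)cc(OC)c1OCc1ccccc1 | intermediate (not isolated)
3 | 4-(benzyloxy)-3,5-dimethoxyphenol | COc1cc(O)cc(OC)c1OCc1ccccc1 | intermediate
4 | 4-(benzyloxy)-2-bromo-3,5-dimethoxyphenol | COc1cc(O)c(Br)c(OC)c1OCc1ccccc1 | intermediate
5 | [4-(benzyloxy)-2-bromo-3,5-dimethoxyphenoxy]trimethylsilane | COc1cc(O[Si](C)(C)C)c(Br)c(OC)c1OCc1ccccc1 | intermediate
6 | lithium 4-(benzyloxy)-3,5-dimethoxy-2-(trimethylsilyl)phenolate | [Li+].COc1cc([O-])c([Si](C)(C)C)c(OC)c1OCc1ccccc1 | intermediate (not isolated)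
7 | 4-(benzyloxy)-3,5-dimethoxy-2-(trimethylsilyl)phenyl trifluoromethanesulfonate | COc1cc(OS(=O)(=O)C(F)(F)F)c([Si](C)(C)C)c(OC)c1OCc1ccccc1 | intermediate
8 | 2,4,6-trimethoxyphenol | COc1cc(OC)c(O)c(OC)c1 | starting material
9 | 4-(benzyloxy)-3,5-dimethoxy-1,2-didehydrobenzene (aryne for rings B, D and F, released from 7) | COC1=CC#CC(OC)=C1OCc1ccccc1 | intermediate (not isolated)
10 | 2-[4-(benzyloxy)-3,5-dimethoxyphenoxy]-1,3,5-trimethoxybenzene | COc1cc(OC)c(Oc2cc(OC)c(OCc3ccccc3)c(OC)c2)c(OC)c1 | intermediate
11 | 2,6-dimethoxy-4-(2,4,6-trimethoxyphenoxy)phenol | COc1cc(OC)c(Oc2cc(OC)c(O)c(OC)c2)c(OC)c1 | intermediate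
12 | trichloroethene | ClC=C(Cl)Cl | starting material
13 | 2-{4-[(E)-1,2-dichloroethenyloxy]-3,5-dimethoxyphenoxy}-1,3,5-trimethoxybenzene | COc1cc(OC)c(Oc2cc(OC)c(O/C(Cl)=C\Cl)c(OC)c2)c(OC)c1 | intermediate
14 | {[2,6-dimethoxy-4-(2,4,6-trimethoxyphenoxy)phenoxy]ethynyl}lithium | [Li]C#COc1c(OC)cc(Oc2c(OC)cc(OC)cc2OC)cc1OC | intermediate (not isolated)
15 | 2-[4-(ethynyloxy)-3,5-dimethoxyphenoxy]-1,3,5-trimethoxybenzene | C#COc1c(OC)cc(Oc2c(OC)cc(OC)cc2OC)cc1OC | intermediate
16 | tributyl{1-[2,6-dimethoxy-4-(2,4,6-trimethoxyphenoxy)phenoxy]ethenyl}stannane | CCCC[Sn](CCCC)(CCCC)C(=C)Oc1c(OC)cc(Oc2c(OC)cc(OC)cc2OC)cc1OC | intermediate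
17 | dimethyl squarate (3,4-dimethoxycyclobut-3-ene-1,2-dione) | COC1=C(OC)C(=O)C1=O | starting material
18 | {1-[2,6-dimethoxy-4-(2,4,6-trimethoxyphenoxy)phenoxy]ethenyl}lithium | [Li]C(=C)Oc1c(OC)cc(Oc2c(OC)cc(OC)cc2OC)cc1OC | intermediate (not isolated)
19 | racemic 4-hydroxy-2,3-dimethoxy-4-{1-[2,6-dimethoxy-4-(2,4,6-trimethoxyphenoxy)phenoxy]ethenyl}cyclobut-2-en-1-one | COC1=C(OC)C(O)(C(=C)Oc2c(OC)cc(Oc3c(OC)cc(OC)cc3OC)cc2OC)C1=O | intermediate
20 | racemic 4-[(tert-butyldimethylsilyl)oxy]-2,3-dimethoxy-4-{1-[2,6-dimethoxy-4-(2,4,6-trimethoxyphenoxy)phenoxy]ethenyl}cyclobut-2-en-1-one | COC1=C(OC)C(O[Si](C)(C)C(C)(C)C)(C(=C)Oc2c(OC)cc(Oc3c(OC)cc(OC)cc3OC)cc2OC)C1=O | intermediate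
21 | (3Z)-4-[(tert-butyldimethylsilyl)oxy]-2,3-dimethoxy-5-[2,6-dimethoxy-4-(2,4,6-trimethoxyphenoxy)phenoxy]hexa-1,3,5-trien-1-one (dienylketene, vinyl group cis to the ketene) | O=C=C(OC)/C(OC)=C(/O[Si](C)(C)C(C)(C)C)C(=C)Oc1c(OC)cc(Oc2c(OC)cc(OC)cc2OC)cc1OC | intermediate (not isolated)
22 | 4-[(tert-butyldimethylsilyl)oxy]-2,3-dimethoxy-5-[2,6-dimethoxy-4-(2,4,6-trimethoxyphenoxy)phenoxy]cyclohexa-2,4-dien-1-one | O=C1CC(Oc2c(OC)cc(Oc3c(OC)cc(OC)cc3OC)cc2OC)=C(O[Si](C)(C)C(C)(C)C)C(OC)=C1OC | intermediate (not isolated)
23 | 4-[(tert-butyldimethylsilyl)oxy]-2,3-dimethoxy-5-[2,6-dimethoxy-4-(2,4,6-trimethoxyphenoxy)phenoxy]phenol | COc1cc(OC)c(Oc2cc(OC)c(Oc3cc(O)c(OC)c(OC)c3O[Si](C)(C)C(C)(C)C)c(OC)c2)c(OC)c1 | intermediate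
24 | tert-butyldimethyl{2,3,4-trimethoxy-6-[2,6-dimethoxy-4-(2,4,6-trimethoxyphenoxy)phenoxy]phenoxy}silane | COc1cc(OC)c(Oc2cc(OC)c(Oc3cc(OC)c(OC)c(OC)c3O[Si](C)(C)C(C)(C)C)c(OC)c2)c(OC)c1 | intermediate
25 | 2,3,4-trimethoxy-6-[2,6-dimethoxy-4-(2,4,6-trimethoxyphenoxy)phenoxy]phenol | COc1cc(OC)c(Oc2cc(OC)c(Oc3cc(OC)c(OC)c(OC)c3O)c(OC)c2)c(OC)c1 | intermediate
26 | permethylated rings A–D tetramer with D4 benzyl ether | COc1cc(OC)c(Oc2cc(OC)c(Oc3cc(OC)c(OC)c(OC)c3Oc3cc(OC)c(OCc4ccccc4)c(OC)c3)c(OC)c2)c(OC)c1 | intermediate
27 | permethylated rings A–D tetramer with D4 hydroxyl free | COc1cc(OC)c(Oc2cc(OC)c(Oc3cc(OC)c(OC)c(OC)c3Oc3cc(OC)c(O)c(OC)c3)c(OC)c2)c(OC)c1 | intermediate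
28 | (E)-1,2-dichloroethenyl ether of 27 at the D4 oxygen | COc1cc(OC)c(Oc2cc(OC)c(Oc3cc(OC)c(OC)c(OC)c3Oc3cc(OC)c(O/C(Cl)=C\Cl)c(OC)c3)c(OC)c2)c(OC)c1 | intermediate
29 | lithium acetylide of ethynyl ether 30 | [Li]C#COc1c(OC)cc(Oc2c(OC)c(OC)c(OC)cc2Oc2c(OC)cc(Oc3c(OC)cc(OC)cc3OC)cc2OC)cc1OC | intermediate (not isolated)
30 | ethynyl ether of 27 at the D4 oxygen | C#COc1c(OC)cc(Oc2c(OC)c(OC)c(OC)cc2Oc2c(OC)cc(Oc3c(OC)cc(OC)cc3OC)cc2OC)cc1OC | intermediate
31 | 1-(tributylstannyl)ethenyl ether of 27 at the D4 oxygen | CCCC[Sn](CCCC)(CCCC)C(=C)Oc1c(OC)cc(Oc2c(OC)c(OC)c(OC)cc2Oc2c(OC)cc(Oc3c(OC)cc(OC)cc3OC)cc2OC)cc1OC | intermediate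
32 | 1-lithioethenyl ether of 27 at the D4 oxygen | [Li]C(=C)Oc1c(OC)cc(Oc2c(OC)c(OC)c(OC)cc2Oc2c(OC)cc(Oc3c(OC)cc(OC)cc3OC)cc2OC)cc1OC | intermediate (not isolated)
33 | racemic 4-hydroxy-2,3-dimethoxy-4-(1-aryloxyethenyl)cyclobut-2-en-1-one, aryl = permethylated rings A–D unit bonded at D4 | COC1=C(OC)C(O)(C(=C)Oc2c(OC)cc(Oc3c(OC)c(OC)c(OC)cc3Oc3c(OC)cc(Oc4c(OC)cc(OC)cc4OC)cc3OC)cc2OC)C1=O | intermediate
34 | racemic 4-[(tert-butyldimethylsilyl)oxy]-2,3-dimethoxy-4-(1-aryloxyethenyl)cyclobut-2-en-1-one, aryl = permethylated rings A–D unit bonded at D4 | COC1=C(OC)C(O[Si](C)(C)C(C)(C)C)(C(=C)Oc2c(OC)cc(Oc3c(OC)c(OC)c(OC)cc3Oc3c(OC)cc(Oc4c(OC)cc(OC)cc4OC)cc3OC)cc2OC)C1=O | intermediate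
35 | (3Z)-dienylketene from 34 (vinyl group cis to the ketene) | O=C=C(OC)/C(OC)=C(/O[Si](C)(C)C(C)(C)C)C(=C)Oc1c(OC)cc(Oc2c(OC)c(OC)c(OC)cc2Oc2c(OC)cc(Oc3c(OC)cc(OC)cc3OC)cc2OC)cc1OC | intermediate (not isolated)
36 | 5-aryloxy-4-[(tert-butyldimethylsilyl)oxy]-2,3-dimethoxycyclohexa-2,4-dien-1-one, aryl = permethylated rings A–D unit bonded at D4 | O=C1CC(Oc2c(OC)cc(Oc3c(OC)c(OC)c(OC)cc3Oc3c(OC)cc(Oc4c(OC)cc(OC)cc4OC)cc3OC)cc2OC)=C(O[Si](C)(C)C(C)(C)C)C(OC)=C1OC | intermediate (not isolated)
37 | permethylated rings A–E pentamer with E3 hydroxyl free and E6 tert-butyldimethylsilyl ether | COc1cc(OC)c(Oc2cc(OC)c(Oc3cc(OC)c(OC)c(OC)c3Oc3cc(OC)c(Oc4cc(O)c(OC)c(OC)c4O[Si](C)(C)C(C)(C)C)c(OC)c3)c(OC)c2)c(OC)c1 | intermediate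
38 | permethylated rings A–E pentamer with E6 tert-butyldimethylsilyl ether | COc1cc(OC)c(Oc2cc(OC)c(Oc3cc(OC)c(OC)c(OC)c3Oc3cc(OC)c(Oc4cc(OC)c(OC)c(OC)c4O[Si](C)(C)C(C)(C)C)c(OC)c3)c(OC)c2)c(OC)c1 | intermediate
39 | permethylated rings A–E pentamer with E6 hydroxyl free | COc1cc(OC)c(Oc2cc(OC)c(Oc3cc(OC)c(OC)c(OC)c3Oc3cc(OC)c(Oc4cc(OC)c(OC)c(OC)c4O)c(OC)c3)c(OC)c2)c(OC)c1 | intermediate
40 | permethylated rings A–F hexamer with F4 benzyl ether | COc1cc(OC)c(Oc2cc(OC)c(Oc3cc(OC)c(OC)c(OC)c3Oc3cc(OC)c(Oc4cc(OC)c(OC)c(OC)c4Oc4cc(OC)c(OCc5ccccc5)c(OC)c4)c(OC)c3)c(OC)c2)c(OC)c1 | intermediate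
41 | permethylated rings A–F hexamer with F4 hydroxyl free | COc1cc(OC)c(Oc2cc(OC)c(Oc3cc(OC)c(OC)c(OC)c3Oc3cc(OC)c(Oc4cc(OC)c(OC)c(OC)c4Oc4cc(OC)c(O)c(OC)c4)c(OC)c3)c(OC)c2)c(OC)c1 | intermediate
42 | 3,4,5-trimethoxyphenol | COc1cc(O)cc(OC)c1OC | starting material
43 | 2-bromo-3,4,5-trimethoxyphenol | COc1cc(O)c(Br)c(OC)c1OC | intermediate
44 | (2-bromo-3,4,5-trimethoxyphenoxy)trimethylsilane | COc1cc(O[Si](C)(C)C)c(Br)c(OC)c1OC | intermediate
45 | lithium 3,4,5-trimethoxy-2-(trimethylsilyl)phenolate | [Li+].COc1cc([O-])c([Si](C)(C)C)c(OC)c1OC | intermediate (not isolated)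
46 | 3,4,5-trimethoxy-2-(trimethylsilyl)phenyl trifluoromethanesulfonate | COc1cc(OS(=O)(=O)C(F)(F)F)c([Si](C)(C)C)c(OC)c1OC | intermediate
47 | 3,4,5-trimethoxy-1,2-didehydrobenzene (aryne for ring G) | COC1=CC#CC(OC)=C1OC | intermediate (not isolated)
48 | permethylated heptamer (octadecamethyl ether of 49) | COc1cc(OC)c(Oc2cc(OC)c(Oc3cc(OC)c(OC)c(OC)c3Oc3cc(OC)c(Oc4cc(OC)c(OC)c(OC)c4Oc4cc(OC)c(Oc5cc(OC)c(OC)c(OC)c5)c(OC)c4)c(OC)c3)c(OC)c2)c(OC)c1 | intermediate
49 | CNP0292517.0, heptamer of rings A–G with eighteen free hydroxyls | Oc1cc(O)c(Oc2cc(O)c(Oc3cc(O)c(O)c(O)c3Oc3cc(O)c(Oc4cc(O)c(O)c(O)c4Oc4cc(O)c(Oc5cc(O)c(O)c(O)c5)c(O)c4)c(O)c3)c(O)c2)c(O)c1 | target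

**Step count and risk**

Total: 31 steps. Longest linear sequence: 28 steps (steps 1–4, 5–26, 30 and 31).

Least certain steps:

Step 12 (key step; the same holds for step 22). The most likely failure is loss of the differentiation between O3 and O6. The product is a very electron-rich hydroquinone monoether that is heated for hours, so the silyl group can be transferred between phenolic oxygens or lost on oxidation to the quinone. The freshly formed phenol can also acylate unreacted ketene. Fallback: give up the silyl differentiation and use the hydroquinone and quinone forms of the same ring. Setting out from 19 (step 11 omitted), heating in degassed toluene should give the hydroquinone 2,3-dimethoxy-5-[2,6-dimethoxy-4-(2,4,6-trimethoxyphenoxy)phenoxy]benzene-1,4-diol F1. This is oxidised with Ag2O to the robust quinone 2,3-dimethoxy-5-[2,6-dimethoxy-4-(2,4,6-trimethoxyphenoxy)phenoxy]cyclohexa-2,5-diene-1,4-dione F2, which can be purified. Reduction with Na2S2O4 returns F1. Mitsunobu methylation with one equivalent of MeOH, PPh3 and diisopropyl azodicarboxylate should favour the hydroxyl that has an ortho hydrogen over the one shielded by aryloxy and methoxy groups, and gives 25, where the route is rejoined.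

Step 9 (and step 19). Part of the tin may be delivered to the terminal carbon, and the α-stannyl enol ether may lose tin by protonolysis during isolation; both would lower the supply of the vinyl anion. Fallback: replace hydrometalation by a polar addition whose regiochemistry is fixed by the ynol ether. Setting out from 15, Markovnikov addition of HBr (TMSBr and one equivalent of MeOH, CH2Cl2, −78 °C) should give 2-{4-[(1-bromoethenyl)oxy]-3,5-dimethoxyphenoxy}-1,3,5-trimethoxybenzene F3. Bromine–lithium exchange with t-BuLi (2 equiv, THF, −78 °C) then gives the vinyllithium 18, and the route continues with the addition to 17 in step 10.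

Step 15 (and steps 5, 25 and 30). The aryne may be consumed by self-reaction, or attacked at its other carbon, before the crowded phenoxide captures it; conversion then stalls or a regioisomeric ether appears. Fallback: form the same C6–O–D1 bond by copper catalysis instead of by an aryne. Setting out from 25, Ullmann-type coupling with the aryl bromide 2-(benzyloxy)-5-bromo-1,3-dimethoxybenzene F4 (CuI, picolinic acid, K3PO4, DMSO, 90 °C) gives 26, where the route is rejoined. The bromide carbon has hydrogens on both sides, so only the phenol is hindered.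

Step 31. Cleavage of the methyl ethers that lie between two oxygen substituents may be incomplete, and the polyphenol may be oxidised during aqueous work-up, giving a mixture that cannot be separated as free phenols. Fallback: isolate through a protected derivative. Setting out from 48, the crude BBr3 product is acetylated (Ac2O, pyridine) to the octadecaacetate of the heptamer F5, which is purified on silica and separated from partially methylated material. Deacetylation with K2CO3 (cat.) in degassed MeOH under argon, followed by acidification, gives 49.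

**Further compounds**

F1 | step 12 | 2,3-dimethoxy-5-[2,6-dimethoxy-4-(2,4,6-trimethoxyphenoxy)phenoxy]benzene-1,4-diol | COc1c(O)cc(Oc2c(OC)cc(Oc3c(OC)cc(OC)cc3OC)cc2OC)c(O)c1OC
F2 | step 12 | 2,3-dimethoxy-5-[2,6-dimethoxy-4-(2,4,6-trimethoxyphenoxy)phenoxy]cyclohexa-2,5-diene-1,4-dione | COC1=C(OC)C(=O)C(Oc2c(OC)cc(Oc3c(OC)cc(OC)cc3OC)cc2OC)=CC1=O
F3 | step 9 | 2-{4-[(1-bromoethenyl)oxy]-3,5-dimethoxyphenoxy}-1,3,5-trimethoxybenzene | C=C(Br)Oc1c(OC)cc(Oc2c(OC)cc(OC)cc2OC)cc1OC
F4 | step 15 | 2-(benzyloxy)-5-bromo-1,3-dimethoxybenzene | COc1cc(Br)cc(OC)c1OCc1ccccc1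
F5 | step 31 | octadecaacetate of 49 | CC(=O)Oc1cc(OC(C)=O)c(Oc2cc(OC(C)=O)c(Oc3cc(OC(C)=O)c(OC(C)=O)c(OC(C)=O)c3Oc3cc(OC(C)=O)c(Oc4cc(OC(C)=O)c(OC(C)=O)c(OC(C)=O)c4Oc4cc(OC(C)=O)c(Oc5cc(OC(C)=O)c(OC(C)=O)c(OC(C)=O)c5)c(OC(C)=O)c4)c(OC(C)=O)c3)c(OC(C)=O)c2)c(OC(C)=O)c1
A1 | alternative 1 | permethylated rings A–B dimer with B4 triisopropylsilyl ether | COc1cc(OC)c(Oc2cc(OC)c(O[Si](C(C)C)(C(C)C)C(C)C)c(OC)c2)c(OC)c1
A2 | alternative 1 | 3,5-dimethoxy-4H-pyran-4-one | COC1=COC=C(OC)C1=O
A3 | alternative 1 | [(2,4,6-trimethoxyphenoxy)methyl]triphenylphosphonium chloride | COc1cc(OC)c(OC[P+](c2ccccc2)(c2ccccc2)c2ccccc2)c(OC)c1.[Cl-]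
A4 | alternative 2 | diethyl 2,4,6-trihydroxy-5-aryloxybenzene-1,3-dicarboxylate carrying the permethylated rings B–G | CCOC(=O)c1c(O)c(C(=O)OCC)c(O)c(Oc2cc(OC)c(Oc3cc(OC)c(OC)c(OC)c3Oc3cc(OC)c(Oc4cc(OC)c(OC)c(OC)c4Oc4cc(OC)c(Oc5cc(OC)c(OC)c(OC)c5)c(OC)c4)c(OC)c3)c(OC)c2)c1O
A5 | alternative 2 | diethyl 2-aryloxypropanedioate carrying the permethylated rings B–G (bonded at B1) | CCOC(=O)C(Oc1cc(OC)c(Oc2cc(OC)c(OC)c(OC)c2Oc2cc(OC)c(Oc3cc(OC)c(OC)c(OC)c3Oc3cc(OC)c(Oc4cc(OC)c(OC)c(OC)c4)c(OC)c3)c(OC)c2)c(OC)c1)C(=O)OCC
A6 | alternative 2 | diethyl 3-oxopentanedioate | CCOC(=O)CC(=O)CC(=O)OCC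
A7 | alternative 3 | heptamer with D5 hydroxyl free, D3 ethyl ether and all other hydroxyls as methyl ethers | COc1cc(OC)c(Oc2cc(OC)c(Oc3cc(OC)c(OC)c(OC)c3Oc3cc(OCC)c(Oc4cc(OC)c(OC)c(OC)c4Oc4cc(OC)c(Oc5cc(OC)c(OC)c(OC)c5)c(OC)c4)c(O)c3)c(OC)c2)c(OC)c1
A8 | alternative 3 | ethynyl ether of the permethylated rings A–C phenol (at the C6 oxygen) | C#COc1c(OC)c(OC)c(OC)cc1Oc1c(OC)cc(Oc2c(OC)cc(OC)cc2OC)cc1OC
A9 | alternative 3 | racemic 4-aryloxy-3-ethoxycyclobut-2-en-1-one carrying the permethylated rings E–G (bonded at E1) | CCOC1=CC(=O)C1Oc1cc(OC)c(OC)c(OC)c1Oc1cc(OC)c(Oc2cc(OC)c(OC)c(OC)c2)c(OC)c1
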